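Saturday's and Sunday's flasks look nearly the same, with equal equivalents and equal loadings. Yet at 30.0 h Saturday's stood at 93.7% product and Sunday's at 76.2%. Sunday's substrate was half of Saturday's, and the mol% loading halved its second catalyst too.

| flask | substrate | coupling partner | free catalyst | second catalyst | remark | time |
|---|---|---|---|---|---|---|
| Saturday's | 10 mM | 1 equiv | 0.05 mol% | 7.3 mol% | run made earlier |  |
| Monday's | 10 mM | 0.67 equiv | 0.05 mol% | 7.3 mol% | run made earlier |  |
| Tuesday's | 10 mM | 1.5 equiv | 0.05 mol% | 7.3 mol% | run made earlier |  |
| Sunday's | 5 mM | 1 equiv | 0.05 mol% | 7.3 mol% | run made earlier |  |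
| gamma | 10 mM (fed, over 10 h) | 1.00 equiv | 0.05 mol% | 7.3 mol% | all else is in the flask from the start; the feed brings no volume worth counting | 2.0 d |
| delta | 10 mM | 1.00 equiv (fed, over 10 h) | 0.05 mol% | 7.3 mol% | all else is in the flask from the start; the feed brings no volume worth counting | 2.0 d |
| epsilon | 10 mM | 1.00 equiv | 0.05 mol% | 7.3 mol% | everything together at the start | 2.0 d |

| run | time / h | product / % |
|---|---|---|
| Saturday's | 2.50 | 58.0 |
| Saturday's | 8.00 | 87.4 |
| Saturday's | 12.0 | 91.1 |
| Saturday's | 20.0 | 93.3 |
| Saturday's | 30.0 | 93.7 |
| Monday's | 2.50 | 49.4 |
| Monday's | 4.00 | 59.4 |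
| Monday's | 8.00 | 66.6 |
| Monday's | 15.0 | 67.0 |
| Monday's | 30.0 | 66.4 |
| Tuesday's | 6.00 | 91.0 |
| Tuesday's | 12.0 | 98.7 |
| Tuesday's | 15.0 | 99.3 |
| Tuesday's | 25.0 | 100.0 |
| Tuesday's | 30.0 | 100.4 |
| Sunday's | 6.00 | 52.2 |
| Sunday's | 12.0 | 68.9 |
| Sunday's | 15.0 | 71.9 |
| Sunday's | 25.0 | 74.7 |
| Sunday's | 30.0 | 76.2 |

(scatter of a reading: 0.5 percentage points)

- the flask with the highest amount of product, in percent of the substrate charged ("all alike" if they lie within 1.5 percentage points) (gamma / delta / epsilon / all alike)
- final product, as a percentage of the substrate charged, in gamma
- final product, as a percentage of the substrate charged, in delta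
- final product, as a percentage of the substrate charged, in epsilon

- the earlier runs were read with a standard deviation of 0.5 percentage points
- steps thought possible: substrate + free catalyst -> free catalyst + intermediate; coupling partner + second catalyst + intermediate -> second catalyst + product; second catalyst -> spent catalyst

I took equal charges as the zero of my scale. Monday's flask stopped at 66.4% with the coupling partner as limiting reagent, and Tuesday's reached 100.4%. At one equivalent, c(intermediate) equals c(coupling partner) once the first step has run. The coupling rate then goes with the square of that c and with the living second catalyst. So the reciprocal of c climbs with the catalyst's accumulated working time, and it stops climbing when the catalyst dies.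

Saturday's stall gives 1.49 mM⁻¹. I call this the coupling budget: the rise of the reciprocal of c(coupling partner) from charge to stall. It should scale with c(second catalyst), so Sunday's flask gets 0.744 mM⁻¹. With that smaller budget and the halved substrate both counted, this reckoning gives Sunday's flask 78.8% product. The reading lay 2.6 percentage points below that, more than the scatter, so I kept the rule as an upper estimate.

Epsilon repeats Saturday's recipe, so I expected Saturday's stall there. I put gamma and delta below it without a figure, since a feed delays the meeting of the partners while the second catalyst ages.

The forecast named epsilon as the best flask, with 88% in gamma, 90% in delta and 94% in epsilon, holding that “low concentration early wastes catalyst life”.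

The flasks gave 86.8% in gamma, 90.3% in delta and 93.8% in epsilon, so epsilon led. The forecast's miss in gamma, 1.2 points, is smaller than the 3.5 points between gamma and delta, so its order stood.

    substrate + free catalyst → free catalyst + intermediate (k = 91000 L mol⁻¹ h⁻¹)
    coupling partner + second catalyst + intermediate → second catalyst + product (k = 6.70 × 10⁵ L² mol⁻² h⁻¹)
    second catalyst → spent catalyst (k = 0.160 h⁻¹)

In gamma the feed ran 10 h against a second-catalyst half-life of 0.18 d. At 0.417 d, 20.2% of the second catalyst remained with 21.7% substrate still unconverted, and at 2.00 d 13.2% intermediate stood beside 13.2% coupling partner. Read the same way, gamma used 44.4% of the budget. Carrying that share to a neighbour of gamma, charged with 2.5 mM substrate, gives 29.2% product. That neighbour gave 25.5%.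

The earlier runs and the new flask come from a simulation for substances that don't exist; noise was put on by code.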